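**Retrosynthetic overview** (longipinane numbering: C1 ketone, C2=C3(Me), bridgeheads C4/C11, cyclobutane C4–C5–C11–C10, seven-membered ring C4–C5–C6(Me2)–C7(OH)–C8(OAng)–C9(OiVal)–C10(Me))
1. Endgame: C9 isovalerate, then C8 angelate, on a tricycle that carries O7/O8 as an L-tartrate acetonide; the enone comes from a saturated C1 silyl ether by oxidation/dehydrogenation.
2. Key disconnection C5–C6 (seven-membered ring, closed last): a tertiary C6 radical (H-atom transfer to an isopropenyl group) adds to the C5 N-tosylhydrazone of a cyclobutanone; sulfinate and N2 then leave, so C5=O becomes C5–H.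
3. Enabling feature: in the bicyclo[3.1.1]heptane the one-carbon bridges C5 and C10 face each other across the cyclobutane, so the C9–C6 chain on C10 (anti to the C1–C3 bridge) lies over the C5 π-face; C5 is CH in the target, so its carbonyl is a traceless handle.
4. Cyclobutane and six-membered ring are formed together by an intramolecular ketene–alkene [2+2] of acyclic acid 15 (C5 = ketene carbonyl; E-alkene puts 10-Me syn and the chain anti; C1–OSiEt3 and C3–Me relay the absolute configuration).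
5. Acid 15 comes from L-tartaric diamide 1 (C6–C9), iodide 4 (C10, C11, C1) and dienolate 11 (C2–C5); ring order: [2+2] (four- and six-membered rings) → seven-membered ring (key step).

Key step: step 14

Remark: 1 and 4 are taken as purchasable (otherwise one step from dimethyl 2,3-O-isopropylidene-L-tartrate and Me2NH, and two steps from but-2-yn-1-ol); in the catalyst-controlled steps 8 and 10 the catalyst antipode is the one that gives the configuration drawn.

Step 1
Reactants: 1 (4R,5R)-N,N,N′,N′,2,2-hexamethyl-1,3-dioxolane-4,5-dicarboxamide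
Product: 2 (4R,5R)-5-acetyl-N,N,2,2-tetramethyl-1,3-dioxolane-4-carboxamide
Conditions: MeMgBr (1.5 equiv), THF, 0 °C; aq NH4Cl
Reagents that add atoms: methylmagnesium bromide, C[Mg]Br
Why: Controlled mono-addition of a Grignard reagent to the C2-symmetric tartaric bis(dimethylamide) (desymmetrisation); the chelated tetrahedral adduct releases the ketone only on work-up and deactivates the second amide, and the tartrate stereocentres are untouched.

Step 2
Reactants: 2
Product: 3 (4R,5S)-N,N,2,2-tetramethyl-5-(prop-1-en-2-yl)-1,3-dioxolane-4-carboxamide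
Conditions: Ph3PCH3Br, KOt-Bu, THF, 0 °C → rt
Reagents that add atoms: methylenetriphenylphosphorane (from methyltriphenylphosphonium bromide and KOt-Bu), C=P(c1ccccc1)(c1ccccc1)c1ccccc1
Why: Wittig methylenation of the ketone with the tertiary amide inert to the ylide; the trans-dioxolane is the thermodynamically preferred arrangement, so the α-centre is not at risk.

Step 3
Reactants: 4 (E)-3-iodobut-2-en-1-ol; 3
Product: 6 hydroxy enone (E)-1-[(4R,5S)-2,2-dimethyl-5-(prop-1-en-2-yl)-1,3-dioxolan-4-yl]-4-hydroxy-2-methylbut-2-en-1-one, via dilithio reagent 5 (not isolated)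
Conditions: 4, t-BuLi (3.1 equiv), Et2O, −78 °C; then 3, −78 → −20 °C; aq NH4Cl
Reagents that add atoms: none
Why: Iodine–lithium exchange gives a configurationally stable (E)-alkenyllithium alkoxide that acylates once on the tertiary amide (ketone released on work-up), so the E geometry needed for the later [2+2] is carried in unchanged.

Step 4
Reactants: 6
Product: 7 diol (1S,2E)-1-[(4S,5S)-2,2-dimethyl-5-(prop-1-en-2-yl)-1,3-dioxolan-4-yl]-2-methylbut-2-ene-1,4-diol
Conditions: Zn(BH4)2, Et2O, −30 °C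
Reagents that add atoms: none
Why: Chelation-controlled (Cram-chelate) 1,2-reduction of the α-alkoxy enone: zinc bridges the carbonyl and the adjacent dioxolane oxygen and hydride enters anti to the ring C–C bond, which sets the new carbinol (C9 of the target) anti (erythro) to the neighbouring oxygen.

Step 5
Reactants: 7
Product: 8 hydroxy enal (2E,4S)-4-[(4S,5S)-2,2-dimethyl-5-(prop-1-en-2-yl)-1,3-dioxolan-4-yl]-4-hydroxy-3-methylbut-2-enal
Conditions: TEMPO (10 mol %), PhI(OAc)2 (1.1 equiv), CH2Cl2, rt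
Reagents that add atoms: none
Why: Oxoammonium (TEMPO) oxidation is selective for the primary allylic alcohol over the hindered secondary one, and the E geometry keeps the free hydroxyl from closing onto the aldehyde.

Step 6
Reactants: 8
Product: 9 silyl enal (2E,4S)-4-[(tert-butyldimethylsilyl)oxy]-4-[(4R,5S)-2,2-dimethyl-5-(prop-1-en-2-yl)-1,3-dioxolan-4-yl]-3-methylbut-2-enal
Conditions: TBSOTf, 2,6-lutidine, CH2Cl2, −78 °C
Reagents that add atoms: tert-butyldimethylsilyl trifluoromethanesulfonate, CC(C)(C)[Si](C)(C)OS(=O)(=O)C(F)(F)F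
Why: Silyl triflate protection of the hindered secondary alcohol under non-nucleophilic base, leaving enal and acetonide untouched.

Step 7
Reactants: 10 ethyl 3-methylbut-2-enoate
Product: 11 tert-butyl[(1-ethoxy-3-methylbuta-1,3-dien-1-yl)oxy]dimethylsilane
Conditions: LDA, THF/DMPU, −78 °C; TBSCl
Reagents that add atoms: tert-butyldimethylsilyl chloride, CC(C)(C)[Si](C)(C)Cl
Why: γ-Deprotonation of the senecioate and O-silylation of the dienolate give the silyl ketene acetal (silyl dienolate formation).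

Step 8
Reactants: 9; 11
Product: 12 ethyl (2E,5S,6E,8S)-8-[(tert-butyldimethylsilyl)oxy]-8-[(4R,5S)-2,2-dimethyl-5-(prop-1-en-2-yl)-1,3-dioxolan-4-yl]-5-hydroxy-3,7-dimethylocta-2,6-dienoate
Conditions: SiCl4 (1.2 equiv), chiral binaphthyldiamine-derived bisphosphoramide (5 mol %), i-Pr2NEt (0.2 equiv), CH2Cl2, −78 °C; aq NaHCO3
Reagents that add atoms: none
Why: Catalytic enantioselective vinylogous Mukaiyama aldol addition (Lewis-base-activated SiCl4): the dienolate attacks through its γ-carbon to give the (E)-enoate, and the catalyst directs it to the Si face of the enal, which sets the (5S) carbinol (C1 of the target) under catalyst control because the existing centres are remote.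

Step 9
Reactants: 12
Product: 13 ethyl (2E,5S,6E,8S)-8-[(tert-butyldimethylsilyl)oxy]-8-[(4R,5S)-2,2-dimethyl-5-(prop-1-en-2-yl)-1,3-dioxolan-4-yl]-3,7-dimethyl-5-[(triethylsilyl)oxy]octa-2,6-dienoate
Conditions: TESOTf, 2,6-lutidine, CH2Cl2, −78 °C
Reagents that add atoms: triethylsilyl trifluoromethanesulfonate, CC[Si](CC)(CC)OS(=O)(=O)C(F)(F)F
Why: Silylation gives a triethylsilyl ether that can later be removed in the presence of the TBS ether.

Step 10
Reactants: 13
Product: 14 ethyl (3R,5S,6E,8S)-8-[(tert-butyldimethylsilyl)oxy]-8-[(4R,5S)-2,2-dimethyl-5-(prop-1-en-2-yl)-1,3-dioxolan-4-yl]-3,7-dimethyl-5-[(triethylsilyl)oxy]oct-6-enoate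
Conditions: Cu(OAc)2·H2O (3 mol %), DTBM-SEGPHOS (3 mol %), (EtO)2MeSiH (2 equiv), t-BuOH (1.5 equiv), toluene, 0 °C → rt
Reagents that add atoms: none
Why: Ligand-controlled copper hydride conjugate reduction of the β,β-disubstituted (E)-enoate (asymmetric 1,4-reduction) sets the (3R) methyl centre and leaves the isolated alkenes alone; this removes the only other HAT-reactive alkene before the key step and places the methyl so that it reinforces the facial bias in step 12.

Step 11
Reactants: 14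
Product: 15 (3R,5S,6E,8S)-8-[(tert-butyldimethylsilyl)oxy]-8-[(4R,5S)-2,2-dimethyl-5-(prop-1-en-2-yl)-1,3-dioxolan-4-yl]-3,7-dimethyl-5-[(triethylsilyl)oxy]oct-6-enoic acid
Conditions: LiOH·H2O, THF/H2O (3:1), 25 °C; then 0.5 M HCl to pH 5, 0 °C
Reagents that add atoms: lithium hydroxide, [Li+].[OH-]
Why: Saponification of the unhindered saturated ethyl ester; the silyl ethers and acetonide are stable to hydroxide.

Step 12
Reactants: 15
Product: 18 bicyclic cyclobutanone 2,7-dimethyl-4-[(triethylsilyl)oxy]-7-{(S)-[(tert-butyldimethylsilyl)oxy][(4R,5S)-2,2-dimethyl-5-(prop-1-en-2-yl)-1,3-dioxolan-4-yl]methyl}bicyclo[3.1.1]heptan-6-one (7-Me syn and side chain anti to the C2–C4 bridge; 2-Me and 4-OSiEt3 on the face turned toward C6), via acid chloride 16 (not isolated), via alkylketene 17 (not isolated)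
Conditions: 1-chloro-N,N,2-trimethylprop-1-en-1-amine (1.2 equiv), CH2Cl2, 0 °C → rt; then added over 6 h to Et3N (5 equiv), toluene, 110 °C, 0.003 M
Reagents that add atoms: none
Why: Intramolecular ketene–alkene [2+2] cycloaddition through a three-atom tether onto a trisubstituted alkene gives the crossed bicyclo[3.1.1]heptan-6-one (ketene carbonyl carbon to the less substituted alkene carbon); suprafacial addition to the E-alkene places the methyl syn and the chain anti on the quaternary bridge, and the alkene face is selected by allylic 1,3-strain at the silyloxy carbon together with the pseudo-equatorial tether methyl, which should set C4, C10 and C11 of the target in the absolute sense.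

Step 13
Reactants: 18
Product: 19 N-tosylhydrazone of 18 at the cyclobutanone carbon
Conditions: TsNHNH2 (1.2 equiv), MeOH/THF, 25 °C
Reagents that add atoms: 4-methylbenzenesulfonohydrazide, Cc1ccc(cc1)S(=O)(=O)NN
Why: Hydrazone condensation at the strained, non-enolisable cyclobutanone, the only carbonyl group present, without acid so the silyl ethers survive.

Step 14
Reactants: 19
Product: 22 tricycle 7,8-O-isopropylidene-9-O-(tert-butyldimethylsilyl)-1-O-(triethylsilyl)longipinane-1,7,8,9-tetrol (ring stereocentres as in 29; 1-O and 3-Me anti to C10), via cyclised tosylhydrazide 20 (not isolated), via diazene 21 (not isolated)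
Conditions: Fe(acac)3 (0.3 equiv), PhSiH3 (2.5 equiv), EtOH/THF (degassed), 60 °C, 0.01 M; then Et3N (5 equiv), MeOH, 65 °C
Reagents that add atoms: none
Why: Proposed new method: an iron hydride formed from Fe(acac)3/PhSiH3 transfers H• to the CH2 of the only alkene (isopropenyl), the tertiary C6 radical adds to C5 of the sulfonylhydrazone C=N, the hydrazinyl radical is reduced to tosylhydrazide 20, and warming with base expels sulfinate to diazene 21 and then N2, leaving C5–H. The closest known reaction types are the iron-mediated Markovnikov hydromethylation of alkenes through formaldehyde sulfonylhydrazone (same acceptor class, same traceless loss of sulfinate and N2) and HAT-initiated intramolecular alkene–hydrazone couplings that close five- and six-membered rings; new here are the seven-membered ring and a cyclobutanone-derived, fully substituted acceptor carbon. The seven-membered ring closes by 7-exo-trig radical addition to C=N, forming the C5–C6 bond and the quaternary gem-dimethyl carbon C6 in the same event. The only new stereocentre is C5: the chain can reach only the C5 face turned toward C10 (cis-1,3 bridge across the cyclobutane), and hydrogen can then arrive only on the outer face, so the configuration is enforced by the ring, while C6 is not stereogenic. The step needs chemoselective HAT and cyclisation faster than radical reduction or cyclobutane opening; this is secured by keeping C1 as a silyl ether and C2–C3 saturated (no second alkene, no β-amino-ketone fragmentation path), by the rigid 1,3-placement of chain and acceptor on the cyclobutane, and by the trans-acetonide, which holds the C9–C8–C7–C6 torsion gauche.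

Step 15
Reactants: 22
Product: 23 C1 alcohol 7,8-O-isopropylidene-9-O-(tert-butyldimethylsilyl)longipinane-1,7,8,9-tetrol
Conditions: HF·pyridine, pyridine, THF, 0 °C
Reagents that add atoms: none
Why: Buffered fluoride cleaves the triethylsilyl ether much faster than the hindered TBS ether (selective desilylation); the acetonide is stable.

Step 16
Reactants: 23
Product: 25 enone 7,8-O-isopropylidene-9-O-(tert-butyldimethylsilyl)-7,8,9-trihydroxylongipin-2-en-1-one, via saturated ketone 24 (not isolated)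
Conditions: IBX (4 equiv), DMSO/toluene, 25 °C then 75 °C
Reagents that add atoms: none
Why: IBX oxidises the alcohol to the ketone and then dehydrogenates it (IBX α,β-dehydrogenation); enolisation is possible only toward C2 because C11 is a bridgehead, so the C2=C3 enone forms regardless of the C3 configuration, which is erased.

Step 17
Reactants: 25
Product: 26 C9 alcohol 7,8-O-isopropylidene-7,8,9-trihydroxylongipin-2-en-1-one
Conditions: TBAF, THF, 25 → 45 °C
Reagents that add atoms: none
Why: Fluoride desilylation of the hindered secondary TBS ether; no ester is present yet, so the basic conditions cannot cause acyl migration.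

Step 18
Reactants: 26
Product: 27 C9 isovalerate 7,8-O-isopropylidene-9-(3-methylbutanoyloxy)-7,8-dihydroxylongipin-2-en-1-one
Conditions: (i-PrCH2CO)2O, DMAP, Et3N, CH2Cl2, 40 °C
Reagents that add atoms: 3-methylbutanoic anhydride, CC(C)CC(=O)OC(=O)CC(C)C
Why: DMAP-catalysed acylation of the only free hydroxyl, so no regioselectivity is required.

Step 19
Reactants: 27
Product: 28 diol 7,8-dihydroxy-9-(3-methylbutanoyloxy)longipin-2-en-1-one
Conditions: AcOH/H2O/THF (3:1:1), 45 °C
Reagents that add atoms: none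
Why: Acid hydrolysis of the strained trans-fused acetonide under conditions too mild to move the ester or disturb the enone.

Step 20
Reactants: 28
Product: 29 target (4R,5S,7S,8R,9S,10R,11R)-8-angeloyloxy-7-hydroxy-9-(3-methylbutanoyloxy)longipin-2-en-1-one
Conditions: angelic acid, 2,4,6-trichlorobenzoyl chloride, Et3N, toluene, 25 °C; then 28, toluene, 75 °C (no DMAP)
Reagents that add atoms: angelic acid (as its 2,4,6-trichlorobenzoyl mixed anhydride), C/C=C(/C)C(=O)O
Why: Yamaguchi-type mixed-anhydride esterification without a nucleophilic catalyst keeps the Z geometry, and the C8 hydroxyl (between two CH–O carbons) should react in preference to the neopentyl C7 hydroxyl next to CMe2.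

**Compound list**
1 | (4R,5R)-N,N,N′,N′,2,2-hexamethyl-1,3-dioxolane-4,5-dicarboxamide | CN(C)C(=O)[C@@H]1OC(C)(C)O[C@H]1C(=O)N(C)C | starting material
2 | (4R,5R)-5-acetyl-N,N,2,2-tetramethyl-1,3-dioxolane-4-carboxamide | CN(C)C(=O)[C@@H]1OC(C)(C)O[C@H]1C(C)=O | intermediate
3 | (4R,5S)-N,N,2,2-tetramethyl-5-(prop-1-en-2-yl)-1,3-dioxolane-4-carboxamide | CN(C)C(=O)[C@@H]1OC(C)(C)O[C@H]1C(C)=C | intermediate
4 | (E)-3-iodobut-2-en-1-ol | OC/C=C(\C)I | starting material
5 | lithium (Z)-3-lithiobut-2-en-1-olate | [Li]OC/C=C(\C)[Li] | intermediate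
6 | (E)-1-[(4R,5S)-2,2-dimethyl-5-(prop-1-en-2-yl)-1,3-dioxolan-4-yl]-4-hydroxy-2-methylbut-2-en-1-one | OC/C=C(\C)C(=O)[C@@H]1OC(C)(C)O[C@H]1C(C)=C | intermediate
7 | (1S,2E)-1-[(4S,5S)-2,2-dimethyl-5-(prop-1-en-2-yl)-1,3-dioxolan-4-yl]-2-methylbut-2-ene-1,4-diol | OC/C=C(\C)[C@H](O)[C@@H]1OC(C)(C)O[C@H]1C(C)=C | intermediate
8 | (2E,4S)-4-[(4S,5S)-2,2-dimethyl-5-(prop-1-en-2-yl)-1,3-dioxolan-4-yl]-4-hydroxy-3-methylbut-2-enal | O=C/C=C(\C)[C@H](O)[C@@H]1OC(C)(C)O[C@H]1C(C)=C | intermediate
9 | (2E,4S)-4-[(tert-butyldimethylsilyl)oxy]-4-[(4R,5S)-2,2-dimethyl-5-(prop-1-en-2-yl)-1,3-dioxolan-4-yl]-3-methylbut-2-enal | O=C/C=C(\C)[C@H](O[Si](C)(C)C(C)(C)C)[C@@H]1OC(C)(C)O[C@H]1C(C)=C | intermediate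
10 | ethyl 3-methylbut-2-enoate | CCOC(=O)C=C(C)C | starting material
11 | tert-butyl[(1-ethoxy-3-methylbuta-1,3-dien-1-yl)oxy]dimethylsilane | C=C(C)C=C(OCC)O[Si](C)(C)C(C)(C)C | intermediate
12 | ethyl (2E,5S,6E,8S)-8-[(tert-butyldimethylsilyl)oxy]-8-[(4R,5S)-2,2-dimethyl-5-(prop-1-en-2-yl)-1,3-dioxolan-4-yl]-5-hydroxy-3,7-dimethylocta-2,6-dienoate | CCOC(=O)/C=C(\C)C[C@H](O)/C=C(\C)[C@H](O[Si](C)(C)C(C)(C)C)[C@@H]1OC(C)(C)O[C@H]1C(C)=C | intermediate
13 | ethyl (2E,5S,6E,8S)-8-[(tert-butyldimethylsilyl)oxy]-8-[(4R,5S)-2,2-dimethyl-5-(prop-1-en-2-yl)-1,3-dioxolan-4-yl]-3,7-dimethyl-5-[(triethylsilyl)oxy]octa-2,6-dienoate | CCOC(=O)/C=C(\C)C[C@H](O[Si](CC)(CC)CC)/C=C(\C)[C@H](O[Si](C)(C)C(C)(C)C)[C@@H]1OC(C)(C)O[C@H]1C(C)=C | intermediate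
14 | ethyl (3R,5S,6E,8S)-8-[(tert-butyldimethylsilyl)oxy]-8-[(4R,5S)-2,2-dimethyl-5-(prop-1-en-2-yl)-1,3-dioxolan-4-yl]-3,7-dimethyl-5-[(triethylsilyl)oxy]oct-6-enoate | CCOC(=O)C[C@H](C)C[C@H](O[Si](CC)(CC)CC)/C=C(\C)[C@H](O[Si](C)(C)C(C)(C)C)[C@@H]1OC(C)(C)O[C@H]1C(C)=C | intermediate
15 | (3R,5S,6E,8S)-8-[(tert-butyldimethylsilyl)oxy]-8-[(4R,5S)-2,2-dimethyl-5-(prop-1-en-2-yl)-1,3-dioxolan-4-yl]-3,7-dimethyl-5-[(triethylsilyl)oxy]oct-6-enoic acid | OC(=O)C[C@H](C)C[C@H](O[Si](CC)(CC)CC)/C=C(\C)[C@H](O[Si](C)(C)C(C)(C)C)[C@@H]1OC(C)(C)O[C@H]1C(C)=C | intermediate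
16 | acid chloride of 15 (same configuration) | ClC(=O)C[C@H](C)C[C@H](O[Si](CC)(CC)CC)/C=C(\C)[C@H](O[Si](C)(C)C(C)(C)C)[C@@H]1OC(C)(C)O[C@H]1C(C)=C | intermediate
17 | (3R,5S,6E,8S)-8-[(tert-butyldimethylsilyl)oxy]-8-[(4R,5S)-2,2-dimethyl-5-(prop-1-en-2-yl)-1,3-dioxolan-4-yl]-3,7-dimethyl-5-[(triethylsilyl)oxy]octa-1,6-dien-1-one (alkylketene) | O=C=C[C@H](C)C[C@H](O[Si](CC)(CC)CC)/C=C(\C)[C@H](O[Si](C)(C)C(C)(C)C)[C@@H]1OC(C)(C)O[C@H]1C(C)=C | intermediate
18 | 2,7-dimethyl-4-[(triethylsilyl)oxy]-7-{(S)-[(tert-butyldimethylsilyl)oxy][(4R,5S)-2,2-dimethyl-5-(prop-1-en-2-yl)-1,3-dioxolan-4-yl]methyl}bicyclo[3.1.1]heptan-6-one; 7-Me syn and side chain anti to the C2–C4 bridge; 2-Me and 4-OSiEt3 on the face turned toward C6; C1/C5 become C4/C11 of 29 | C=C(C)[C@@H]4OC(C)(C)O[C@H]4[C@@H](O[Si](C)(C)C(C)(C)C)[C@@]1(C)[C@@H]2[C@@H](O[Si](CC)(CC)CC)C[C@@H](C)[C@H]1C2=O | intermediate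
19 | N-tosylhydrazone of 18 at C6 (same configuration) | C=C(C)[C@@H]4OC(C)(C)O[C@H]4[C@@H](O[Si](C)(C)C(C)(C)C)[C@@]1(C)[C@@H]2[C@@H](O[Si](CC)(CC)CC)C[C@@H](C)[C@H]1C2=NNS(=O)(=O)c5ccc(C)cc5 | intermediate
20 | 5-(2-tosylhydrazinyl) derivative of 22 (N on C5 on the outer face; otherwise as 22) | CC4(C)O[C@@H]1[C@@H](O4)C(C)(C)[C@]2(NNS(=O)(=O)c5ccc(C)cc5)[C@H]3[C@@H](O[Si](CC)(CC)CC)C[C@@H](C)[C@@H]2[C@@]3(C)[C@@H]1O[Si](C)(C)C(C)(C)C | intermediate
21 | 5-diazenyl derivative of 22 (otherwise as 22) | CC4(C)O[C@@H]1[C@@H](O4)C(C)(C)[C@]2(N=N)[C@H]3[C@@H](O[Si](CC)(CC)CC)C[C@@H](C)[C@@H]2[C@@]3(C)[C@@H]1O[Si](C)(C)C(C)(C)C | intermediate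
22 | 7,8-O-isopropylidene-9-O-(tert-butyldimethylsilyl)-1-O-(triethylsilyl)longipinane-1,7,8,9-tetrol; C4, C5, C7–C11 as in 29; 1-O and 3-Me anti to C10 | CC4(C)O[C@@H]1[C@@H](O4)C(C)(C)[C@@H]2[C@H]3[C@@H](O[Si](CC)(CC)CC)C[C@@H](C)[C@@H]2[C@@]3(C)[C@@H]1O[Si](C)(C)C(C)(C)C | intermediate
23 | 7,8-O-isopropylidene-9-O-(tert-butyldimethylsilyl)longipinane-1,7,8,9-tetrol (configuration as 22) | CC4(C)O[C@@H]1[C@@H](O4)C(C)(C)[C@@H]2[C@H]3[C@@H](O)C[C@@H](C)[C@@H]2[C@@]3(C)[C@@H]1O[Si](C)(C)C(C)(C)C | intermediate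
24 | 7,8-O-isopropylidene-9-O-(tert-butyldimethylsilyl)-7,8,9-trihydroxylongipinan-1-one (configuration as 22) | CC4(C)O[C@@H]1[C@@H](O4)C(C)(C)[C@@H]2[C@H]3C(=O)C[C@@H](C)[C@@H]2[C@@]3(C)[C@@H]1O[Si](C)(C)C(C)(C)C | intermediate
25 | 7,8-O-isopropylidene-9-O-(tert-butyldimethylsilyl)-7,8,9-trihydroxylongipin-2-en-1-one (ring stereocentres as in 29) | CC4(C)O[C@@H]1[C@@H](O4)C(C)(C)[C@@H]2[C@H]3C(=O)C=C(C)[C@@H]2[C@@]3(C)[C@@H]1O[Si](C)(C)C(C)(C)C | intermediate
26 | 7,8-O-isopropylidene-7,8,9-trihydroxylongipin-2-en-1-one (ring stereocentres as in 29) | CC4(C)O[C@@H]1[C@@H](O4)C(C)(C)[C@@H]2[C@H]3C(=O)C=C(C)[C@@H]2[C@@]3(C)[C@@H]1O | intermediate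
27 | 7,8-O-isopropylidene-9-(3-methylbutanoyloxy)-7,8-dihydroxylongipin-2-en-1-one (ring stereocentres as in 29) | CC4(C)O[C@@H]1[C@@H](O4)C(C)(C)[C@@H]2[C@H]3C(=O)C=C(C)[C@@H]2[C@@]3(C)[C@@H]1OC(=O)CC(C)C | intermediate
28 | 7,8-dihydroxy-9-(3-methylbutanoyloxy)longipin-2-en-1-one (ring stereocentres as in 29) | O[C@@H]1[C@@H](O)C(C)(C)[C@@H]2[C@H]3C(=O)C=C(C)[C@@H]2[C@@]3(C)[C@@H]1OC(=O)CC(C)C | intermediate
29 | (4R,5S,7S,8R,9S,10R,11R)-8-[(Z)-2-methylbut-2-enoyloxy]-7-hydroxy-9-(3-methylbutanoyloxy)longipin-2-en-1-one | C/C=C(/C)C(=O)O[C@@H]1[C@@H](O)C(C)(C)[C@@H]2[C@H]3C(=O)C=C(C)[C@@H]2[C@@]3(C)[C@@H]1OC(=O)CC(C)C | target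

Total step count: 20. Longest linear sequence: 19 (steps 1–6 and 8–20; step 7 is a one-step side branch).

**Steps most likely to fail**

1. Step 14 (proposed new method). The tertiary C6 radical may be reduced, or the alkene isomerised, before the slow 7-exo closure; the strained hydrazinyl radical or hydrazide may also open the cyclobutane before nitrogen is lost. Fallback with known chemistry, setting out from 18: cobalt-mediated Markovnikov hydrobromination (Co(acac)2, t-BuOOH, Et3SiH, TsBr) gives the tertiary bromide F1. Condensation with 1-amino-2-phenylaziridine gives the N-aziridinylimine F2. Slow addition of Bu3SnH/AIBN in refluxing benzene then runs the established tin-hydride radical cyclisation onto an N-aziridinylimine: the aminyl radical collapses at once with loss of styrene and N2, and the C5 radical is quenched by the stannane. The route is rejoined at 22.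

2. Step 12. The ketene may oligomerise or convert poorly because the alkene is flanked by two allylic C–O bonds and a branched substituent, and facial selectivity may erode at 110 °C. Fallback, setting out from 15: amide coupling with pyrrolidine gives the pyrrolidine amide F3. Tf2O and 2,6-di-tert-butyl-4-methylpyridine in 1,2-dichloroethane convert it into the keteniminium triflate F4, which is more electrophilic than the ketene and cannot dimerise. It cyclises to the cyclobutaniminium triflate F5, and aqueous NaHCO3 hydrolysis rejoins the route at 18.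

3. Step 20. Slow acylation of the hindered C8 hydroxyl may let the activated angelate isomerise (Z to E) and allow acyl transfer to C7–OH or migration of the C9 isovalerate. Fallback, setting out from 28: bis-silylation (TESOTf, 2,6-lutidine) gives the bis-triethylsilyl ether F6. Selective acidic cleavage of the less hindered C8 silyl ether (PPTS, MeOH/CH2Cl2, −10 °C) gives the C7 mono-silyl ether F7, which has a single free hydroxyl. Forcing acylation with excess mixed anhydride then gives the C7-silylated angelate F8, and HF·pyridine removes the silyl group to rejoin the route at 29.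

**Further compounds**
F1 | step 14 | 2-bromopropan-2-yl analogue of 18 (Markovnikov HBr adduct of the isopropenyl group) | CC(C)(Br)[C@@H]4OC(C)(C)O[C@H]4[C@@H](O[Si](C)(C)C(C)(C)C)[C@@]1(C)[C@@H]2[C@@H](O[Si](CC)(CC)CC)C[C@@H](C)[C@H]1C2=O
F2 | step 14 | N-(2-phenylaziridin-1-yl)imine of F1 | CC(C)(Br)[C@@H]4OC(C)(C)O[C@H]4[C@@H](O[Si](C)(C)C(C)(C)C)[C@@]1(C)[C@@H]2[C@@H](O[Si](CC)(CC)CC)C[C@@H](C)[C@H]1C2=NN5CC5c6ccccc6
F3 | step 12 | pyrrolidine amide of acid 15 | O=C(N2CCCC2)C[C@H](C)C[C@H](O[Si](CC)(CC)CC)/C=C(\C)[C@H](O[Si](C)(C)C(C)(C)C)[C@@H]1OC(C)(C)O[C@H]1C(C)=C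
F4 | step 12 | keteniminium triflate derived from F3 | C(=C=[N+]2CCCC2)[C@H](C)C[C@H](O[Si](CC)(CC)CC)/C=C(\C)[C@H](O[Si](C)(C)C(C)(C)C)[C@@H]1OC(C)(C)O[C@H]1C(C)=C.[O-]S(=O)(=O)C(F)(F)F
F5 | step 12 | pyrrolidinium (iminium) triflate of cyclobutanone 18 | C=C(C)[C@@H]4OC(C)(C)O[C@H]4[C@@H](O[Si](C)(C)C(C)(C)C)[C@@]1(C)[C@@H]2[C@@H](O[Si](CC)(CC)CC)C[C@@H](C)[C@H]1C2=[N+]5CCCC5.[O-]S(=O)(=O)C(F)(F)F
F6 | step 20 | 7,8-bis-O-(triethylsilyl) ether of 28 | CC[Si](CC)(CC)O[C@@H]1[C@@H](O[Si](CC)(CC)CC)C(C)(C)[C@@H]2[C@H]3C(=O)C=C(C)[C@@H]2[C@@]3(C)[C@@H]1OC(=O)CC(C)C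
F7 | step 20 | 7-O-(triethylsilyl) ether of 28 | O[C@@H]1[C@@H](O[Si](CC)(CC)CC)C(C)(C)[C@@H]2[C@H]3C(=O)C=C(C)[C@@H]2[C@@]3(C)[C@@H]1OC(=O)CC(C)C
F8 | step 20 | 7-O-(triethylsilyl) ether of 29 | C/C=C(/C)C(=O)O[C@@H]1[C@@H](O[Si](CC)(CC)CC)C(C)(C)[C@@H]2[C@H]3C(=O)C=C(C)[C@@H]2[C@@]3(C)[C@@H]1OC(=O)CC(C)C
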